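# Proposed synthesis of CNP0326301.1 by hydroxycyclobutenone ring expansion

## Analysis of the target

The target 23 is a naphthazarin: a 5,8-dihydroxy-1,4-naphthoquinone with ring A as the benzenoid diol and ring B as the quinone (C1=O, C2, C3–H, C4=O). C2 carries a 2,2-dimethylcyclobutyl group bonded through its fully substituted carbon C1', and the C1' oxygen is esterified with angelic acid 19 (cyclobutane numbering: C1' carbinol, C2' C(CH3)2, C3' and C4' CH2). C1' is the only stereocentre and is (R); it bears O, C2 of ring B, the quaternary C2' and C4'H2, has no neighbouring stereocentre to relay from, and must be set in absolute terms. The Z double bond of the ester is the only other stereo-element.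

The angelate isomerises to the tiglate under nucleophilic, basic, acidic or prolonged thermal stress. The naphthazarin is redox-active, base-sensitive and tautomerises between rings A and B, and the cyclobutane is strained. Because C2 is the β-carbon of the C4 enone, an oxygen lone pair on C1' can push the C1'–C2' bond onto C2, so a free hydroxyl (under acid or as the alkoxide) threatens ring expansion to a spiro cyclopentanone, whereas the ester does not.

The difficulty is a hindered, enantiopure tertiary carbinol centre next to a quaternary carbon and an electron-poor ring. C1' cannot act as a nucleophile, and adding a quinone-ring nucleophile to ketone 1 offers no dependable asymmetric control. The strategy reads C1, C2, C3–H and C4 of ring B as the four carbons of the 3-monosubstituted cyclobutene-1,2-dione 10, whose two sp2 carbons are the carbons of a terminal alkyne, and reads C4a, C8a and ring A as a 2,5-dimethoxyphenyl group. Because the 5,8-dioxygenated naphthalene is unchanged when C2 and C3 are exchanged, it does not matter which dione carbonyl receives the aryl group, and C1' can be set at the outset by enantioselective alkynylation of 1.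

## Retrosynthetic reasoning

**23 to 21.** The two phenolic O–H groups of ring A are traced back to O–CH3. No skeletal bond is cut; the gain is that the redox-labile naphthazarin appears only in the last operation. The forward reaction has to remove both methyl groups oxidatively, through diquinone 22, and return two electrons, at a stage where the acylated C1' is immune to the acidic medium.

**21 to 18 and 19.** The acyl–oxygen bond at C1' is cut. It is cut late because the angelate would survive neither aryllithium 12 nor the thermolysis, where it would sit ortho to a phenol in 16 and could migrate or be eliminated. It is cut no later because the ester must be in place before the final acidic oxidation. The forward reaction has to acylate a hindered tertiary hydroxyl without base and without Z to E isomerisation, which is the role of mixed anhydride 20.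

**18 to 17 to 16.** The Si–O bond and the quinone oxidation level are adjusted. The silyl ether is carried from the start because it is the one group on C1' that tolerates organolithium, silver-assisted hydrolysis and heat. Oxidation of 16 to 17 precedes silyl removal so that the free carbinol never coexists with an electron-rich, ionisation-prone naphthalene.

**16 to 13 (key disconnection).** The C1–C8a bond of ring B is cut, which unravels the naphthalenediol into vinylketene 14 and further into the 4-aryl-4-hydroxycyclobutenone 13. Cutting here turns ring B into a four-membered ring assembled from small pieces, and keeps all bond changes away from C1'. The forward reaction is a thermal cascade through 14 and dienone 15 that is driven by strain release and aromatisation.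

**13 to 10 and 12.** The C4–C4a bond (carbinol carbon to aryl) is cut, giving dione 10 and aryllithium 12 from bromide 11. The symmetric substitution of 12 removes any regiochemical demand on this addition.

**10 to 9 to 6 and 8.** The C1–C2 and C3–C4 bonds of the future ring B are cut in a [2+2] sense, giving alkyne 6 and dichloroketene 8 (from 7). The two chlorines of 9 hold the oxidation level of the second carbonyl of 10. Either orientation of the cycloaddition leads to the same dione.

**6 to 5 to 4 to 1 and 2.** The C1'–C2 bond is cut between the carbinol carbon and the alkyne. This is the only C–C bond ever made at C1', and it is made on the commercial four-membered ketone 1 by face-selective delivery of alkynylzinc 3. The quaternary C2' on one flank and a CH2 on the other give the catalyst the largest possible steric contrast.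

## Alternatives that were turned down

**Alternative 1:** The cyclobutane is disconnected at C2'–C3' and C1'–C4'. The forward step is a catalytic formal [2+2]. Under a Lewis-acid-activated chiral oxazaborolidine, the tetrasubstituted silyl enol ether A2 attacks the β-carbon of acrylate A3 through its C(CH3)2 terminus. The ester enolate then closes on the silyloxycarbenium carbon C1' to give A1, with the ester on C4' trans to the silyloxy group.
- For: it is convergent, it creates the ring and C1' catalytically in one step, and the naphthalene core is already complete. On these points it is as strong as or stronger than the chosen route.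
- Against: the nucleophilic carbon of A2 is fully substituted, the product holds two adjacent quaternary carbons beside a methoxy-flanked naphthalene, and A1 is a donor–acceptor cyclobutane that can reopen by a retro-aldol path. The strong Lewis acid must coexist with four aryl methyl ethers. The ester carbon on C4' is superfluous and costs about three steps to remove (saponification, Barton decarboxylation).
- In its place the chosen strategy offers a purchased, intact cyclobutane, no carbon to excise, and a C–C bond at C1' made by adding a slim alkynyl group to a strained ketone.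

**Alternative 2:** The C1'–C4' bond is disconnected as a ring contraction. Irradiating crystals of the enantiopure α-acetoxy ketone A5 cleaves the bond from C1' to the carbonyl carbon, expels the carbonyl group, and recombines the radical pair inside the lattice to give acetate A4 with retention.
- For: the step needs no reagent, is stereospecific and avoids any hindered polar bond formation. In stereospecificity it is stronger than a catalyst-controlled addition.
- Against: only C1' stabilises a radical (aryl, acyloxy). C4' would be a primary radical, so loss of the carbonyl from the acyl radical is slow and re-closure should dominate. A5 already contains the same congested stereocentre, so the stereochemical problem is only moved. A4 holds just a dimethoxybenzene ring, so the second ring of the naphthazarin must still be annulated and the acetate exchanged for the angelate.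
- In its place the chosen strategy builds ring B in the very step that joins the fragments and reaches the target in 11 steps.

**Alternative 3:** The C1'–C2' bond is disconnected. The enantiopure benzylic carbamate A7 is lithiated at C1'. The carbanion is captured by the tethered tertiary pinacol boronate to form a five-membered boronate complex, and a 1,2-shift of the C2'–B bond to C1' expels the carbamate, contracting the ring to cyclobutyl boronate A6. Oxidation then gives the carbinol with retention.
- For: chirality is transferred stereospecifically from a secondary centre that is easy to obtain pure, the boron-to-oxygen exchange is dependable, and acylation can be done as an alkoxide at the arene stage. On enantiocontrol and on the acylation it is stronger.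
- Against: the migration must join two fully substituted carbons while forming a four-membered ring, with a tertiary migrating group on a hindered boronate. In such cases complex formation is reversible and migration slow, so racemisation of the lithiated carbamate or return to A7 should compete. A7 itself needs a multistep synthesis.
- In its place the chosen strategy offers bond constructions that are helped, not opposed, by ring strain, and a shorter sequence.

Key step: step 7

## Remarks on the chemistry

- The naphthazarin tautomers of 23 interconvert rapidly; the tautomer with the side chain on the quinone ring stands for the compound.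
- The sense of induction in step 1 has to be assigned on this ketone; the ligand antipode that gives the (R)-carbinol 4 is used, both antipodes being accessible from the two enantiomers of 10-camphorsulfonic acid.

## Route

Step 1
Reactants: 1 2,2-dimethylcyclobutan-1-one; 2 ethynyltrimethylsilane
Product: 4 (1R)-2,2-dimethyl-1-[(trimethylsilyl)ethynyl]cyclobutan-1-ol, via methyl[(trimethylsilyl)ethynyl]zinc 3 (not isolated)
Conditions: 2 (3 equiv), ZnMe2 (3 equiv), toluene, rt; Cu(OTf)2 (10 mol%), camphor-derived N-benzyl 2-exo-hydroxy-10-sulfonamide ligand (10 mol%), then 1, 0 °C → rt; aq. NH4Cl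
Reagents that add atoms: none
Why: Catalytic enantioselective alkynylation of a ketone by an alkynylzinc; the flanks of the carbonyl (quaternary carbon against CH2) differ as much as tert-alkyl against primary alkyl, the best case for face discrimination in dialkyl ketones, and the chiral Lewis acid complex delivers the acetylide to the face that sets C1' as (R).

Step 2
Reactants: 4 (1R)-2,2-dimethyl-1-[(trimethylsilyl)ethynyl]cyclobutan-1-ol
Product: 5 triethyl({(1R)-2,2-dimethyl-1-[(trimethylsilyl)ethynyl]cyclobutyl}oxy)silane
Conditions: Et3SiOTf, 2,6-lutidine, CH2Cl2, −78 → 0 °C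
Reagents that add atoms: triethylsilyl trifluoromethanesulfonate, CC[Si](CC)(CC)OS(=O)(=O)C(F)(F)F
Why: O-Silylation of a tertiary propargylic alcohol with a silyl triflate; the slim alkynyl group leaves the hydroxyl accessible and no bond to C1' is touched.

Step 3
Reactants: 5 triethyl({(1R)-2,2-dimethyl-1-[(trimethylsilyl)ethynyl]cyclobutyl}oxy)silane
Product: 6 triethyl{[(1R)-1-ethynyl-2,2-dimethylcyclobutyl]oxy}silane
Conditions: K2CO3 (0.3 equiv), MeOH, rt
Reagents that add atoms: none
Why: Base-catalysed methanolysis of the C(sp)–Si bond; the hindered tertiary O–SiEt3 group should be inert to carbonate in methanol.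

Step 4
Reactants: 6 triethyl{[(1R)-1-ethynyl-2,2-dimethylcyclobutyl]oxy}silane; 7 trichloroacetyl chloride
Product: 9 4,4-dichloro-3-[(1R)-2,2-dimethyl-1-(triethylsilyloxy)cyclobutyl]cyclobut-2-en-1-one, via dichloroketene 8 (not isolated)
Conditions: Zn–Cu couple, Et2O/DME (4:1), 35 °C, slow addition of 7 (2 equiv)
Reagents that add atoms: none
Why: Ketene–alkyne [2+2] cycloaddition; dichloroketene from reductive dechlorination of 7 is electrophilic enough for an unactivated terminal alkyne and bonds through its carbonyl carbon to the terminal alkyne carbon. DME binds ZnCl2 to suppress chloride migration and silyl cleavage, and either orientation would lead to the same dione 10.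

Step 5
Reactants: 9 4,4-dichloro-3-[(1R)-2,2-dimethyl-1-(triethylsilyloxy)cyclobutyl]cyclobut-2-en-1-one
Product: 10 3-[(1R)-2,2-dimethyl-1-(triethylsilyloxy)cyclobutyl]cyclobut-3-ene-1,2-dione
Conditions: AgOCOCF3 (2.2 equiv), 2,6-di-tert-butyl-4-methylpyridine (2.2 equiv), MeCN/H2O (10:1), 0 °C → rt, dark
Reagents that add atoms: water, O
Why: Silver-assisted hydrolysis of a geminal dihalide flanking a cyclobutenone carbonyl; Ag+ abstracts chloride from the allylic CCl2 carbon, the chlorine-stabilised cation is captured at that carbon, and loss of the second chloride leaves the C=O. The hindered pyridine scavenges acid so that the silyl ether, which protects C1' against ring expansion, stays on.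

Step 6
Reactants: 10 3-[(1R)-2,2-dimethyl-1-(triethylsilyloxy)cyclobutyl]cyclobut-3-ene-1,2-dione; 11 2-bromo-1,4-dimethoxybenzene
Product: 13 4-(2,5-dimethoxyphenyl)-2-[(1R)-2,2-dimethyl-1-(triethylsilyloxy)cyclobutyl]-4-hydroxycyclobut-2-en-1-one (both C4 epimers), via (2,5-dimethoxyphenyl)lithium 12 (not isolated)
Conditions: 11, n-BuLi (1.05 equiv), THF, −78 °C; cannulated into 10, THF, −78 °C; aq. NH4Cl at −78 °C
Reagents that add atoms: none
Why: Bromine–lithium exchange, then 1,2-addition of the aryllithium to the strained, electrophilic dione (inverse addition against double addition). The bulky C3 substituent should steer attack to the remote carbonyl next to C–H, and neither the site nor the face of attack matters because both are erased in step 7.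

Step 7
Reactants: 13 4-(2,5-dimethoxyphenyl)-2-[(1R)-2,2-dimethyl-1-(triethylsilyloxy)cyclobutyl]-4-hydroxycyclobut-2-en-1-one (both C4 epimers)
Product: 16 2-[(1R)-2,2-dimethyl-1-(triethylsilyloxy)cyclobutyl]-5,8-dimethoxynaphthalene-1,4-diol, via vinylketene 14 (not isolated), via 8a-H dienone 15 (not isolated)
Conditions: degassed p-xylene (0.01 M), 138 °C (reflux), Ar, 1–2 h
Reagents that add atoms: none
Why: This is the thermal ring expansion of a 4-aryl-4-hydroxycyclobutenone (Moore rearrangement), a known reaction type for this substrate class. Conrotatory 4π-electrocyclic opening of the bond between the carbonyl carbon and the carbinol carbon gives vinylketene 14. The hydroxyl, as the donor on the breaking bond, rotates outward, so the aryl group ends up cis to the ketene. Ring B then closes by 6π-electrocyclisation of the ketene carbon onto the free ortho carbon of the aryl group, forming C1–C8a and giving dienone 15, which tautomerises to the aromatic diol 16. Release of cyclobutenone strain and aromatisation drive the cascade. No stereocentre is formed: the carbinol centre is destroyed, so both epimers of 13 converge, and C1' is a spectator under neutral aprotic conditions that spare the silyl ether. The required regioselectivity is built in, since the other ortho position carries a methoxy group, and a product from aryl addition at the other dione carbonyl would be the same compound because 2- and 3-substituted 5,8-dimethoxynaphthalene-1,4-diols are identical. High dilution and exclusion of oxygen limit ketene dimerisation and premature oxidation.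

Step 8
Reactants: 16 2-[(1R)-2,2-dimethyl-1-(triethylsilyloxy)cyclobutyl]-5,8-dimethoxynaphthalene-1,4-diol
Product: 17 2-[(1R)-2,2-dimethyl-1-(triethylsilyloxy)cyclobutyl]-5,8-dimethoxynaphthalene-1,4-dione
Conditions: Ag2O (3 equiv), Na2SO4, Et2O, rt
Reagents that add atoms: none
Why: Two-electron oxidation of an electron-rich 1,4-naphthalenediol to the quinone under neutral, anhydrous conditions; the methyl ethers of ring A and the silyl ether are inert.

Step 9
Reactants: 17 2-[(1R)-2,2-dimethyl-1-(triethylsilyloxy)cyclobutyl]-5,8-dimethoxynaphthalene-1,4-dione
Product: 18 2-[(1R)-1-hydroxy-2,2-dimethylcyclobutyl]-5,8-dimethoxynaphthalene-1,4-dione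
Conditions: HF·pyridine, pyridine, THF, 0 °C → rt
Reagents that add atoms: none
Why: Fluoride-driven Si–O cleavage under buffered, weakly acidic conditions that neither form the C1' alkoxide nor strongly activate the quinone, the two triggers for ring expansion of 18.

Step 10
Reactants: 18 2-[(1R)-1-hydroxy-2,2-dimethylcyclobutyl]-5,8-dimethoxynaphthalene-1,4-dione; 19 angelic acid [(2Z)-2-methylbut-2-enoic acid]
Product: 21 (1R)-1-(5,8-dimethoxy-1,4-dioxo-1,4-dihydronaphthalen-2-yl)-2,2-dimethylcyclobutyl (2Z)-2-methylbut-2-enoate, via angelic 2,4,6-trichlorobenzoic anhydride 20 (not isolated)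
Conditions: 19, 2,4,6-trichlorobenzoyl chloride, Et3N, toluene, rt, 2 h; then 18, toluene, 80 °C, dark
Reagents that add atoms: none
Why: Yamaguchi-type mixed-anhydride acylation without a nucleophilic catalyst, the established way to angelates without Z to E isomerisation. The alcohol attacks the unhindered angeloyl carbonyl of 20, no alkoxide is formed, and C1' keeps its configuration because only the O–H bond reacts.

Step 11
Reactants: 21 (1R)-1-(5,8-dimethoxy-1,4-dioxo-1,4-dihydronaphthalen-2-yl)-2,2-dimethylcyclobutyl (2Z)-2-methylbut-2-enoate
Product: 23 (1R)-1-(5,8-dihydroxy-1,4-dioxo-1,4-dihydronaphthalen-2-yl)-2,2-dimethylcyclobutyl (2Z)-2-methylbut-2-enoate, via diquinone 22 (not isolated)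
Conditions: AgO (4 equiv), 6 M HNO3, acetone, rt, 5–10 min; then aq. Na2S2O4, CH2Cl2/H2O, rt, air work-up
Reagents that add atoms: water, O
Why: Oxidative demethylation of the p-dimethoxyarene ring (water adds at the methoxy-bearing carbons and methanol leaves) gives diquinone 22, which dithionite reduces by two electrons to the naphthazarin. The acylated C1' on an electron-poor ring can neither ionise nor rearrange in the acid, and the conjugated trisubstituted alkene should be inert to the oxidant on this time scale.

## Compound list

1 | 2,2-dimethylcyclobutan-1-one | CC1(C)CCC1=O | starting material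
2 | ethynyltrimethylsilane | C#C[Si](C)(C)C | starting material
3 | methyl[(trimethylsilyl)ethynyl]zinc | C[Zn]C#C[Si](C)(C)C | intermediate
4 | (1R)-2,2-dimethyl-1-[(trimethylsilyl)ethynyl]cyclobutan-1-ol | O[C@]1(C#C[Si](C)(C)C)CCC1(C)C | intermediate
5 | triethyl({(1R)-2,2-dimethyl-1-[(trimethylsilyl)ethynyl]cyclobutyl}oxy)silane | CC[Si](CC)(CC)O[C@]1(C#C[Si](C)(C)C)CCC1(C)C | intermediate
6 | triethyl{[(1R)-1-ethynyl-2,2-dimethylcyclobutyl]oxy}silane | CC[Si](CC)(CC)O[C@]1(C#C)CCC1(C)C | intermediate
7 | trichloroacetyl chloride | ClC(Cl)(Cl)C(Cl)=O | starting material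
8 | dichloroketene | ClC(Cl)=C=O | intermediate
9 | 4,4-dichloro-3-[(1R)-2,2-dimethyl-1-(triethylsilyloxy)cyclobutyl]cyclobut-2-en-1-one | CC[Si](CC)(CC)O[C@]1(C2=CC(=O)C2(Cl)Cl)CCC1(C)C | intermediate
10 | 3-[(1R)-2,2-dimethyl-1-(triethylsilyloxy)cyclobutyl]cyclobut-3-ene-1,2-dione | CC[Si](CC)(CC)O[C@]1(C2=CC(=O)C2=O)CCC1(C)C | intermediate
11 | 2-bromo-1,4-dimethoxybenzene | COc1ccc(OC)c(Br)c1 | starting material
12 | (2,5-dimethoxyphenyl)lithium | [Li]c1cc(OC)ccc1OC | intermediate
13 | 4-(2,5-dimethoxyphenyl)-2-[(1R)-2,2-dimethyl-1-(triethylsilyloxy)cyclobutyl]-4-hydroxycyclobut-2-en-1-one, both C4 epimers | CC[Si](CC)(CC)O[C@]1(C2=CC(O)(c3cc(OC)ccc3OC)C2=O)CCC1(C)C | intermediate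
14 | (3E)-4-(2,5-dimethoxyphenyl)-2-[(1R)-2,2-dimethyl-1-(triethylsilyloxy)cyclobutyl]-4-hydroxybuta-1,3-dien-1-one | CC[Si](CC)(CC)O[C@]1(C(=C=O)/C=C(/O)c2cc(OC)ccc2OC)CCC1(C)C | intermediate
15 | 2-[(1R)-2,2-dimethyl-1-(triethylsilyloxy)cyclobutyl]-4-hydroxy-5,8-dimethoxy-8aH-naphthalen-1-one | CC[Si](CC)(CC)O[C@]1(C2=CC(O)=C3C(OC)=CC=C(OC)C3C2=O)CCC1(C)C | intermediate
16 | 2-[(1R)-2,2-dimethyl-1-(triethylsilyloxy)cyclobutyl]-5,8-dimethoxynaphthalene-1,4-diol | CC[Si](CC)(CC)O[C@]1(c2cc(O)c3c(OC)ccc(OC)c3c2O)CCC1(C)C | intermediate
17 | 2-[(1R)-2,2-dimethyl-1-(triethylsilyloxy)cyclobutyl]-5,8-dimethoxynaphthalene-1,4-dione | CC[Si](CC)(CC)O[C@]1(C2=CC(=O)c3c(OC)ccc(OC)c3C2=O)CCC1(C)C | intermediate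
18 | 2-[(1R)-1-hydroxy-2,2-dimethylcyclobutyl]-5,8-dimethoxynaphthalene-1,4-dione | O[C@]1(C2=CC(=O)c3c(OC)ccc(OC)c3C2=O)CCC1(C)C | intermediate
19 | angelic acid, (2Z)-2-methylbut-2-enoic acid | C/C=C(/C)C(=O)O | starting material
20 | (2Z)-2-methylbut-2-enoic 2,4,6-trichlorobenzoic anhydride | C/C=C(/C)C(=O)OC(=O)c1c(Cl)cc(Cl)cc1Cl | intermediate
21 | (1R)-1-(5,8-dimethoxy-1,4-dioxo-1,4-dihydronaphthalen-2-yl)-2,2-dimethylcyclobutyl (2Z)-2-methylbut-2-enoate | C/C=C(/C)C(=O)O[C@]1(C2=CC(=O)c3c(OC)ccc(OC)c3C2=O)CCC1(C)C | intermediate
22 | (1R)-2,2-dimethyl-1-(1,4,5,8-tetraoxo-1,4,5,8-tetrahydronaphthalen-2-yl)cyclobutyl (2Z)-2-methylbut-2-enoate | C/C=C(/C)C(=O)O[C@]1(C2=CC(=O)C3=C(C2=O)C(=O)C=CC3=O)CCC1(C)C | intermediate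
23 | (1R)-1-(5,8-dihydroxy-1,4-dioxo-1,4-dihydronaphthalen-2-yl)-2,2-dimethylcyclobutyl (2Z)-2-methylbut-2-enoate | C/C=C(/C)C(=O)O[C@]1(C2=CC(=O)c3c(O)ccc(O)c3C2=O)CCC1(C)C | target

## Step count and least certain steps

Total step count: 11. Longest linear sequence: 11 steps (1 to 23); 2, 7, 11 and 19 are commercial and enter without steps of their own.

**Step 7 (key step).** The vinylketene may be diverted before it closes. The bulky substituent on the ketene carbon slows the 6π closure, which leaves room for ketene dimerisation, for capture of the ketene by the C4 hydroxyl after inward rotation (furanone formation), or for thermal loss of the silyl group followed by ring expansion.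
Fallback, setting out from 6 and 11 and returning at 17: aryllithium 12 (from 11) is treated with Cr(CO)6 and then Me3OBF4 to give pentacarbonyl[(2,5-dimethoxyphenyl)(methoxy)methylidene]chromium F1. Heating F1 with alkyne 6 in THF at 55 °C (Dötz benzannulation, the bulky alkyne substituent ending next to the phenol) and exposure to air should give 2-[(1R)-2,2-dimethyl-1-(triethylsilyloxy)cyclobutyl]-4,5,8-trimethoxynaphthalen-1-ol F2. Oxidation of F2 with (NH4)2Ce(NO3)6 in aqueous MeCN at 0 °C gives 17. This path also bypasses steps 4 to 6.

**Step 10.** Acylation of the hindered tertiary hydroxyl may be too slow. Prolonged heating then lets thermal Z to E isomerisation of the activated acid, or ring expansion of 18, take over.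
Fallback, setting out from 16 and returning at 21 and 22: the acylation is moved to an arene stage where an alkoxide is safe.
- Methylation of 16 (Me2SO4, K2CO3, acetone, reflux, Ar) gives triethyl{[(1R)-2,2-dimethyl-1-(1,4,5,8-tetramethoxynaphthalen-2-yl)cyclobutyl]oxy}silane F3.
- Bu4NF in THF gives (1R)-2,2-dimethyl-1-(1,4,5,8-tetramethoxynaphthalen-2-yl)cyclobutan-1-ol F4.
- The lithium alkoxide of F4 (LiN(SiMe3)2, THF, −78 °C) is acylated with angelic anhydride F5 (from 19 and dicyclohexylcarbodiimide) to give (1R)-2,2-dimethyl-1-(1,4,5,8-tetramethoxynaphthalen-2-yl)cyclobutyl (2Z)-2-methylbut-2-enoate F6.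
- (NH4)2Ce(NO3)6 in aqueous MeCN oxidises one ring of F6, giving 21 together with its isomer (1R)-1-(1,4-dimethoxy-5,8-dioxo-5,8-dihydronaphthalen-2-yl)-2,2-dimethylcyclobutyl (2Z)-2-methylbut-2-enoate F7. Both enter step 11, since both give diquinone 22.

**Step 5.** The allyl-type cation formed on chloride abstraction may be captured at the C–H terminus instead of the chlorine-bearing carbon, chloride may shift to the 2,4-dichloro isomer, or acid may strip the silyl ether and open the way to ring expansion.
Fallback, setting out from 9 and returning at 13: the order of events is reversed. Aryllithium 12 is added to the ketone of 9 at −78 °C to give 4,4-dichloro-1-(2,5-dimethoxyphenyl)-3-[(1R)-2,2-dimethyl-1-(triethylsilyloxy)cyclobutyl]cyclobut-2-en-1-ol F8 (both epimers). Its CCl2 group is no longer flanked by a carbonyl, so it should ionise more readily, and buffered AgOCOCF3 in aqueous MeCN would unmask the ketone to give 13 directly, avoiding dione 10.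

**Step 1.** Facial discrimination may be insufficient, because uncatalysed addition of the achiral alkynylzinc to the strained, very electrophilic cyclobutanone competes with the ligand-controlled path.
Fallback, setting out from 1 and 2 and returning at 4: deprotonation of 2 with n-BuLi (THF, −78 °C) and addition to 1 gives racemic 2,2-dimethyl-1-[(trimethylsilyl)ethynyl]cyclobutan-1-ol F9. F9 is resolved by preparative chromatography on a chiral stationary phase, and the (R)-enantiomer is carried on as 4.

**Step 11.** Over-oxidation, acid-promoted isomerisation of the angelate, or addition of nucleophiles to the highly electrophilic diquinone 22 before it is reduced may erode the product.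
Fallback, setting out from 21 and returning at 23: the redox detour is replaced by chelation-assisted ether cleavage. BCl3 in CH2Cl2 at −78 °C coordinates between each peri methoxy oxygen and the neighbouring quinone carbonyl and removes the two methyl groups, and aqueous work-up gives 23 without passing through 22. This fallback makes no new compound (F0).

## Further compounds

F1 | step 7 | pentacarbonyl[(2,5-dimethoxyphenyl)(methoxy)methylidene]chromium | COC(c1cc(OC)ccc1OC)=[Cr](=C=O)(=C=O)(=C=O)(=C=O)=C=O
F2 | step 7 | 2-[(1R)-2,2-dimethyl-1-(triethylsilyloxy)cyclobutyl]-4,5,8-trimethoxynaphthalen-1-ol | CC[Si](CC)(CC)O[C@]1(c2cc(OC)c3c(OC)ccc(OC)c3c2O)CCC1(C)C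
F3 | step 10 | triethyl{[(1R)-2,2-dimethyl-1-(1,4,5,8-tetramethoxynaphthalen-2-yl)cyclobutyl]oxy}silane | CC[Si](CC)(CC)O[C@]1(c2cc(OC)c3c(OC)ccc(OC)c3c2OC)CCC1(C)C
F4 | step 10 | (1R)-2,2-dimethyl-1-(1,4,5,8-tetramethoxynaphthalen-2-yl)cyclobutan-1-ol | O[C@]1(c2cc(OC)c3c(OC)ccc(OC)c3c2OC)CCC1(C)C
F5 | step 10 | angelic anhydride, (2Z)-2-methylbut-2-enoic anhydride | C/C=C(/C)C(=O)OC(=O)/C(C)=C\C
F6 | step 10 | (1R)-2,2-dimethyl-1-(1,4,5,8-tetramethoxynaphthalen-2-yl)cyclobutyl (2Z)-2-methylbut-2-enoate | C/C=C(/C)C(=O)O[C@]1(c2cc(OC)c3c(OC)ccc(OC)c3c2OC)CCC1(C)C
F7 | step 10 | (1R)-1-(1,4-dimethoxy-5,8-dioxo-5,8-dihydronaphthalen-2-yl)-2,2-dimethylcyclobutyl (2Z)-2-methylbut-2-enoate | C/C=C(/C)C(=O)O[C@]1(c2cc(OC)c3c(c2OC)C(=O)C=CC3=O)CCC1(C)C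
F8 | step 5 | 4,4-dichloro-1-(2,5-dimethoxyphenyl)-3-[(1R)-2,2-dimethyl-1-(triethylsilyloxy)cyclobutyl]cyclobut-2-en-1-ol, both C1 epimers | CC[Si](CC)(CC)O[C@]1(C2=CC(O)(c3cc(OC)ccc3OC)C2(Cl)Cl)CCC1(C)C
F9 | step 1 | racemic 2,2-dimethyl-1-[(trimethylsilyl)ethynyl]cyclobutan-1-ol | C[Si](C)(C)C#CC1(O)CCC1(C)C
F0 | step 11 | none | none
A1 | alternative 1 | 2,2,2-trifluoroethyl 2-(tert-butyldimethylsilyloxy)-3,3-dimethyl-2-(1,4,5,8-tetramethoxynaphthalen-2-yl)cyclobutane-1-carboxylate, ester trans to silyloxy, carbinol carbon as in the target | CC(C)(C)[Si](C)(C)O[C@]1(c2cc(OC)c3c(OC)ccc(OC)c3c2OC)[C@@H](C(=O)OCC(F)(F)F)CC1(C)C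
A2 | alternative 1 | tert-butyldimethyl{[2-methyl-1-(1,4,5,8-tetramethoxynaphthalen-2-yl)prop-1-en-1-yl]oxy}silane | CC(C)=C(O[Si](C)(C)C(C)(C)C)c1cc(OC)c2c(OC)ccc(OC)c2c1OC
A3 | alternative 1 | 2,2,2-trifluoroethyl acrylate | C=CC(=O)OCC(F)(F)F
A4 | alternative 2 | (R)-1-(2,5-dimethoxyphenyl)-2,2-dimethylcyclobutyl acetate | CC(=O)O[C@]1(c2cc(OC)ccc2OC)CCC1(C)C
A5 | alternative 2 | (R)-1-(2,5-dimethoxyphenyl)-5,5-dimethyl-2-oxocyclopentyl acetate | CC(=O)O[C@]1(c2cc(OC)ccc2OC)C(=O)CCC1(C)C
A6 | alternative 3 | pinacol [2,2-dimethyl-1-(1,4,5,8-tetramethoxynaphthalen-2-yl)cyclobutyl]boronate, boron in the place of the ester oxygen of the target | CC1(C)OB([C@]2(c3cc(OC)c4c(OC)ccc(OC)c4c3OC)CCC2(C)C)OC1(C)C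
A7 | alternative 3 | 4-methyl-4-(4,4,5,5-tetramethyl-1,3,2-dioxaborolan-2-yl)-1-(1,4,5,8-tetramethoxynaphthalen-2-yl)pentyl N,N-diisopropylcarbamate | CC(C)N(C(C)C)C(=O)O[C@@H](CCC(C)(C)B1OC(C)(C)C(C)(C)O1)c1cc(OC)c2c(OC)ccc(OC)c2c1OC
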